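## Retrosynthetic overview

1. Target ⇒ global desilylation; Hofmann elimination of a C13 Mannich base (exo-methylene); O8 acylation with (Z)-2-(silyloxymethyl)but-2-enoic acid made from crotonaldehyde.
2. Ring B (ten-membered carbocycle) ⇒ ring-closing metathesis at C2=C3 between a vinyl epoxide and a 2-substituted 1,3-diene carried on a preformed cis-γ-lactone.
3. Ring A (γ-lactone) ⇒ oxidative cleavage of a C7 allyl group and closure onto O6; diene ⇒ Stille vinylation of a (Z)-alkenyl iodide from trans-hydroalumination/iodination of a propargylic alcohol.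
4. cis-Epoxide ⇒ Sharpless epoxidation of a Z-allylic alcohol released from a 4-methyl-5,6-dihydropyran-2-one (Chan's-diene aldol at C8, enol triflate, cuprate).
5. C6/C7/C8 ⇒ ketoreductase reduction of an alkynyl β-keto ester, Fráter–Seebach allylation, Felkin/1,3-anti Mukaiyama aldol. Ring order: temporary dihydropyranone (later opened) → oxirane → γ-lactone (ring A) → carbocycle (ring B).

Assumption: the SMILES is read literally (cis-fused 6,12-lactone, (1R,10S)-cis-epoxide, 6S,7R,8S, ring-cis C2=C3 and C4=C5, Z side-chain ester); atom labels follow the target (C1/C10 epoxide, C6 lactone carbinol, C7 junction, C8 ester carbinol, C11–C13 methylene lactone, C14 methyl, C15 CH2OH); the (R)-selective ketoreductase of step 3 is taken from a commercial screening panel.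

Abbreviations: TBDPS = tert-butyldiphenylsilyl, TES = triethylsilyl, TBS = tert-butyldimethylsilyl, PMB = 4-methoxybenzyl.

## Route

Step 1
Reactants: 1 tert-butyl(diphenyl)(prop-2-yn-1-yloxy)silane; 2 N-methoxy-N-methylcarbamoyl chloride
Product: 4 4-[(tert-butyldiphenylsilyl)oxy]-N-methoxy-N-methylbut-2-ynamide, via lithium acetylide 3 (not isolated)
Conditions: n-BuLi, THF, −78 °C; then 2, −78 → 0 °C; aq. NH4Cl
Reagents that add atoms: N-methoxy-N-methylcarbamoyl chloride (2), CON(C)C(Cl)=O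
Why: acylation of a lithium acetylide by a carbamoyl chloride gives the Weinreb ynamide directly (C5–C6 bond), with no stereocentre involved.

Step 2
Reactants: 4 Weinreb ynamide; 5 ethyl acetate
Product: 7 ethyl 6-[(tert-butyldiphenylsilyl)oxy]-3-oxohex-4-ynoate, via lithium enolate 6 (not isolated)
Conditions: LiN(iPr)2, 5, THF, −78 °C; then 4, −78 °C; aq. NH4Cl
Reagents that add atoms: ethyl acetate (5), CCOC(C)=O
Why: Claisen-type acylation of the ester enolate by the Weinreb amide, whose chelated adduct releases the β-keto ester only on work-up and so prevents over-addition.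

Step 3
Reactants: 7 alkynyl β-keto ester
Product: 8 ethyl (3R)-6-[(tert-butyldiphenylsilyl)oxy]-3-hydroxyhex-4-ynoate
Conditions: ketoreductase (NADPH-dependent, (R)-selective hit from a commercial panel), NADP+ (cat.), iPrOH (15 vol%), KH2PO4/K2HPO4 buffer pH 7, DMSO (5 vol%), 30 °C
Reagents that add atoms: none
Why: enzymatic asymmetric ketone reduction (ketoreductase with isopropanol-coupled cofactor recycling) transfers hydride to one face of the achiral ketone and sets C6 as the (R)-carbinol in high ee.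

Step 4
Reactants: 8 hydroxy ester; 9 allyl bromide
Product: 11 ethyl (2S,3R)-6-[(tert-butyldiphenylsilyl)oxy]-3-hydroxy-2-(prop-2-en-1-yl)hex-4-ynoate, via dilithio dianion 10 (not isolated)
Conditions: LiN(iPr)2 (2.2 equiv), THF, −78 → −20 °C; then 9, DMPU, −78 → −10 °C; aq. NH4Cl
Reagents that add atoms: allyl bromide (9), C=CCBr
Why: Fráter–Seebach alkylation of the chelated alkoxide–enolate dianion occurs anti to the C6 oxygen and sets C7 (6,7-anti, the future cis-lactone relationship).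

Step 5
Reactants: 11 allylated hydroxy ester
Product: 13 (2R,3R,4Z)-6-[(tert-butyldiphenylsilyl)oxy]-5-iodo-2-(prop-2-en-1-yl)hex-4-ene-1,3-diol, via cyclic alkenylalanate 12 (not isolated)
Conditions: NaAlH2(OCH2CH2OMe)2 (4 equiv), THF, 0 °C → rt; then I2, THF, −78 → 0 °C; aq. Na2S2O3
Reagents that add atoms: iodine, II
Why: the hydride reduces the ester to the C8 alcohol and, directed by the C6 alkoxide, adds H–Al trans across the alkyne with Al on C4 (hydroxyl-directed trans-hydroalumination), and iodinolysis with retention gives the alkenyl iodide with C6 cis to iodine.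

Step 6
Reactants: 13 iodo diol
Product: 14 (2R,4R,5R)-4-[(1Z)-3-[(tert-butyldiphenylsilyl)oxy]-2-iodoprop-1-en-1-yl]-2-(4-methoxyphenyl)-5-(prop-2-en-1-yl)-1,3-dioxane
Conditions: 4-MeOC6H4CH(OMe)2, PPTS (cat.), CH2Cl2, rt
Reagents that add atoms: 4-methoxybenzaldehyde dimethyl acetal, COC(OC)c1ccc(OC)cc1
Why: acid-catalysed transacetalisation of the 1,3-diol under thermodynamic control gives the all-equatorial chair, which fixes the acetal carbon.

Step 7
Reactants: 14 p-methoxybenzylidene acetal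
Product: 15 (2R,3R,4Z)-6-[(tert-butyldiphenylsilyl)oxy]-5-iodo-3-[(4-methoxybenzyl)oxy]-2-(prop-2-en-1-yl)hex-4-en-1-ol
Conditions: iBu2AlH, CH2Cl2, −78 → 0 °C
Reagents that add atoms: none
Why: regioselective reductive acetal opening, in which aluminium binds the less hindered primary oxygen, leaves PMB on the secondary O6 and frees the C8 alcohol.

Step 8
Reactants: 15 primary alcohol
Product: 16 (2S,3R,4Z)-6-[(tert-butyldiphenylsilyl)oxy]-5-iodo-3-[(4-methoxybenzyl)oxy]-2-(prop-2-en-1-yl)hex-4-enal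
Conditions: Dess–Martin periodinane, CH2Cl2, 0 °C → rt
Reagents that add atoms: none
Why: Dess–Martin oxidation under non-basic conditions gives the α-branched aldehyde without epimerising C7 (used crude).

Step 9
Reactants: 16 aldehyde; 17 Chan's diene
Product: 18 methyl (5S,6R,7R,8Z)-10-[(tert-butyldiphenylsilyl)oxy]-5-hydroxy-9-iodo-7-[(4-methoxybenzyl)oxy]-3-oxo-6-(prop-2-en-1-yl)dec-8-enoate
Conditions: 17, BF3·OEt2, CH2Cl2, −78 °C; aq. NaHCO3, then brief 1 M HCl/THF
Reagents that add atoms: Chan's diene (17), COC(O[Si](C)(C)C)=CC(=C)O[Si](C)(C)C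
Why: Mukaiyama aldol addition in which Felkin–Anh control from C7 and 1,3-anti induction from the β-OPMB group reinforce each other for this 6,7-anti aldehyde, setting C8 (7,8-syn, 6,8-anti).

Step 10
Reactants: 18 δ-hydroxy-β-keto ester
Product: 19 (6S)-6-[(4R,5R,6Z)-8-[(tert-butyldiphenylsilyl)oxy]-7-iodo-5-[(4-methoxybenzyl)oxy]octa-1,6-dien-4-yl]oxane-2,4-dione
Conditions: K2CO3, MeOH, rt; then 1 M HCl to pH 3
Reagents that add atoms: none
Why: base-mediated lactonisation (intramolecular transesterification) masks O8 and places C1 and C10 in a six-membered ring that will lock the olefin geometry.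

Step 11
Reactants: 19 pyrandione
Product: 20 (2S)-2-[(4R,5R,6Z)-8-[(tert-butyldiphenylsilyl)oxy]-7-iodo-5-[(4-methoxybenzyl)oxy]octa-1,6-dien-4-yl]-6-oxo-3,6-dihydro-2H-pyran-4-yl trifluoromethanesulfonate
Conditions: Tf2O, Et3N, CH2Cl2, −78 °C
Reagents that add atoms: triflic anhydride, O=S(=O)(OS(=O)(=O)C(F)(F)F)C(F)(F)F
Why: O-sulfonylation of the cyclic vinylogous acid gives the enol triflate, whose endocyclic olefin can only be cis.

Step 12
Reactants: 20 enol triflate
Product: 21 (6S)-6-[(4R,5R,6Z)-8-[(tert-butyldiphenylsilyl)oxy]-7-iodo-5-[(4-methoxybenzyl)oxy]octa-1,6-dien-4-yl]-4-methyl-5,6-dihydro-2H-pyran-2-one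
Conditions: Me2CuLi (from CuI and MeLi), THF, −78 °C; aq. NH4Cl
Reagents that add atoms: lithium dimethylcuprate, [Li+].C[Cu-]C
Why: cuprate addition–elimination on the β-triflyloxy enoate installs C14 within minutes at −78 °C, a temperature at which the alkenyl iodide is inert.

Step 13
Reactants: 21 methyl dihydropyranone
Product: 22 (2Z,5S,6R,7R,8Z)-10-[(tert-butyldiphenylsilyl)oxy]-9-iodo-7-[(4-methoxybenzyl)oxy]-3-methyl-6-(prop-2-en-1-yl)deca-2,8-diene-1,5-diol
Conditions: iBu2AlH (3.5 equiv), CH2Cl2, −78 → 0 °C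
Reagents that add atoms: none
Why: exhaustive 1,2-reduction of the unsaturated δ-lactone releases the Z-trisubstituted allylic alcohol (geometry inherited from the ring) together with the C8 hydroxyl.

Step 14
Reactants: 22 Z-allylic diol
Product: 23 (2R,3S,5S,6R,7R,8Z)-10-[(tert-butyldiphenylsilyl)oxy]-2,3-epoxy-9-iodo-7-[(4-methoxybenzyl)oxy]-3-methyl-6-(prop-2-en-1-yl)dec-8-ene-1,5-diol
Conditions: Ti(OiPr)4 (20 mol%), D-(−)-diethyl tartrate (24 mol%), t-BuOOH, 4 Å MS, CH2Cl2, −20 °C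
Reagents that add atoms: tert-butyl hydroperoxide, CC(C)(C)OO
Why: Sharpless asymmetric epoxidation, in which the titanium–D-tartrate catalyst delivers oxygen to the face of the allylic alcohol that gives the (1R,10S)-cis-epoxide (reagent control), while the allyl and iodo olefins are not allylic alcohols and stay untouched.

Step 15
Reactants: 23 epoxy diol
Product: 24 (2R,3S,5S,6S,7R,8Z)-10-[(tert-butyldiphenylsilyl)oxy]-2,3-epoxy-9-iodo-7-[(4-methoxybenzyl)oxy]-3-methyl-6-(prop-2-en-1-yl)-1,5-bis(triethylsilyloxy)dec-8-ene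
Conditions: Et3SiCl, imidazole, DMAP (cat.), DMF, 0 °C → rt
Reagents that add atoms: chlorotriethylsilane, CC[Si](Cl)(CC)CC
Why: silylation of both hydroxyls makes the primary TES ether a latent aldehyde and blocks O8 against the competing 8,12-lactone.

Step 16
Reactants: 24 bis-TES ether
Product: 26 C12 aldehyde (allyl group of 24 cut to CH2CHO on C7), via vicinal diol 25 (not isolated)
Conditions: OsO4 (2 mol%), NMO, acetone/H2O, 0 °C → rt; then NaIO4, THF/H2O
Reagents that add atoms: 4-methylmorpholine N-oxide (terminal oxidant, oxygen delivered through OsO4), C[N+]1([O-])CCOCC1; water, O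
Why: Lemieux–Johnson-type cleavage, in which dihydroxylation is selective for the terminal monosubstituted olefin over the deactivated, hindered iodo-olefin and periodate then cleaves the diol.

Step 17
Reactants: 26 aldehyde
Product: 28 five-membered lactol (O6–C12 hemiacetal; anomer mixture), via hydroxy aldehyde 27 (not isolated)
Conditions: DDQ, CH2Cl2/pH 7 buffer, 0 °C
Reagents that add atoms: none
Why: oxidative PMB cleavage frees O6, which closes at once onto the C12 aldehyde to form the ring A skeleton (cis at C6/C7 as a consequence of the 6,7-anti relationship).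

Step 18
Reactants: 28 lactol
Product: 29 iodo γ-lactone (cis-fused 6,12-lactone; 4Z-iodide; C8-OTES; C2-OTES; 1R,10S-epoxide)
Conditions: TEMPO (cat.), PhI(OAc)2, CH2Cl2, rt
Reagents that add atoms: none
Why: TEMPO/PhI(OAc)2 oxidation of the lactol gives the γ-butyrolactone without affecting silyl ethers, epoxide or alkenyl iodide.

Step 19
Reactants: 29 iodo γ-lactone; 30 tributyl(vinyl)stannane
Product: 31 diene lactone (C4 iodide replaced by vinyl)
Conditions: Pd(PPh3)4 (5 mol%), CuI (20 mol%), DMF, 40 °C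
Reagents that add atoms: tributyl(vinyl)stannane (30), C=C[Sn](CCCC)(CCCC)CCCC
Why: Stille coupling with retention of the alkenyl geometry forms C3–C4 while the epoxide is still non-allylic and therefore inert to zerovalent palladium.

Step 20
Reactants: 31 diene lactone
Product: 33 epoxy aldehyde (C2 = CHO), via primary alcohol 32 (not isolated)
Conditions: (COCl)2, DMSO, CH2Cl2, −78 → −40 °C; then Et3N, −78 → 0 °C
Reagents that add atoms: none
Why: Swern conditions cleave the primary TES ether selectively and oxidise the liberated alcohol in the same pot, leaving the secondary TES ether intact.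

Step 21
Reactants: 33 epoxy aldehyde
Product: 34 vinyl epoxide seco-lactone
Conditions: Ph3PCH3Br, KN(SiMe3)2, THF, −78 → 0 °C
Reagents that add atoms: methyltriphenylphosphonium bromide, C[P+](c1ccccc1)(c1ccccc1)c1ccccc1.[Br-]
Why: Wittig methylenation of the epoxy aldehyde (the oxirane α-carbon cannot epimerise) supplies the second metathesis terminus.

Step 22
Reactants: 34 vinyl epoxide seco-lactone
Product: 35 macrocyclic dienyl epoxide lactone (ring B closed; C8-OTES; C15-OTBDPS)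
Conditions: second-generation Grubbs catalyst RuCl2(=CHPh)(PCy3)(H2IMes) (10 mol%), 1,4-benzoquinone (cat.), toluene (1 mM), 60 °C
Reagents that add atoms: none
Why: ring-closing metathesis between the vinyl epoxide and the terminal diene olefin closes the ten-membered ring, the chain being pre-folded by the cis-epoxide, the cis-lactone and the C4=C5 geometry so that only the cis C2=C3 olefin fits.

Step 23
Reactants: 35 macrocyclic lactone
Product: 37 Mannich base (CH2NMe2 on C11; C11 epimers), via lithium enolate 36 (not isolated)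
Conditions: LiN(iPr)2, THF, −78 °C; then CH2=NMe2+ I−, −78 → 0 °C
Reagents that add atoms: N,N-dimethylmethyleneiminium iodide (Eschenmoser's salt), C=[N+](C)C.[I-]
Why: Mannich aminomethylation of the lactone enolate introduces C13, and the new C11 centre is inconsequential because it becomes sp2.

Step 24
Reactants: 37 Mannich base
Product: 38 C8 alcohol (Mannich base; TBDPS retained)
Conditions: HF·pyridine, pyridine, THF, 0 °C
Reagents that add atoms: none
Why: buffered fluoride desilylation removes the secondary TES ether selectively in the presence of the TBDPS ether, while the Michael acceptor is still masked.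

Step 25
Reactants: 39 (E)-but-2-enal
Product: 40 (2Z)-2-iodobut-2-enal
Conditions: I2, K2CO3, DMAP (cat.), THF/H2O, rt
Reagents that add atoms: iodine, II
Why: α-iodination of the enal by a Baylis–Hillman-type addition–iodination–elimination keeps methyl trans to the formyl group and gives the Z-iodide.

Step 26
Reactants: 40 iodo enal
Product: 41 (2Z)-2-iodobut-2-en-1-ol
Conditions: NaBH4, CeCl3·7H2O, MeOH, 0 °C
Reagents that add atoms: none
Why: Luche 1,2-reduction of the enal leaves the alkenyl iodide and its geometry untouched.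

Step 27
Reactants: 41 iodo alcohol
Product: 42 tert-butyl{[(2Z)-2-iodobut-2-en-1-yl]oxy}dimethylsilane
Conditions: t-BuMe2SiCl, imidazole, CH2Cl2, rt
Reagents that add atoms: tert-butyldimethylsilyl chloride, CC(C)(C)[Si](C)(C)Cl
Why: routine silyl protection of the primary alcohol.

Step 28
Reactants: 42 iodo silyl ether
Product: 44 (2Z)-2-({[tert-butyl(dimethyl)silyl]oxy}methyl)but-2-enoic acid, via vinyllithium 43 (not isolated)
Conditions: t-BuLi (2 equiv), Et2O, −78 °C; then CO2, −78 °C; cold 1 M HCl to pH 3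
Reagents that add atoms: carbon dioxide, O=C=O
Why: iodine–lithium exchange and carboxylation both proceed with retention, so the carboxyl group ends cis to the methyl group (angelate-type Z acid).

Step 29
Reactants: 38 C8 alcohol; 44 Z acid
Product: 46 O8 ester (Mannich base; both silyl ethers in place), via mixed anhydride 45 (not isolated)
Conditions: 44, 2,4,6-Cl3C6H2COCl, Et3N, toluene, rt; then 38, toluene, 50 °C (no DMAP)
Reagents that add atoms: acid 44, OC(=O)/C(=C\C)CO[Si](C)(C)C(C)(C)C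
Why: Yamaguchi esterification run without a nucleophilic catalyst avoids Z→E isomerisation of the enoate and retains configuration at C8 because only the O–H bond is engaged.

Step 30
Reactants: 46 ester Mannich base
Product: 48 bis-silyl ether of the target (α-methylene lactone unveiled), via ammonium iodide 47 (not isolated)
Conditions: MeI, CH2Cl2/MeOH, rt; then aq. NaHCO3, EtOAc, rt
Reagents that add atoms: none
Why: quaternisation followed by Hofmann-type β-elimination forms the α-methylene-γ-butyrolactone under near-neutral conditions tolerated by the dienyl epoxide and the Z-ester.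

Step 31
Reactants: 48 bis-silyl ether
Product: 49 target, CNP0293319.3
Conditions: HF·pyridine, pyridine, THF, 0 °C → rt
Reagents that add atoms: none
Why: global fluoride desilylation of the primary TBS and TBDPS ethers under buffered conditions spares the dienyl epoxide, the methylene lactone and the Z-ester.

## Compound list

1 | tert-butyl(diphenyl)(prop-2-yn-1-yloxy)silane | C#CCO[Si](c1ccccc1)(c1ccccc1)C(C)(C)C | starting material
2 | N-methoxy-N-methylcarbamoyl chloride | CON(C)C(Cl)=O | starting material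
3 | lithium acetylide of 1 (not isolated) | [Li]C#CCO[Si](c1ccccc1)(c1ccccc1)C(C)(C)C | intermediate
4 | 4-[(tert-butyldiphenylsilyl)oxy]-N-methoxy-N-methylbut-2-ynamide | CON(C)C(=O)C#CCO[Si](c1ccccc1)(c1ccccc1)C(C)(C)C | intermediate
5 | ethyl acetate | CCOC(C)=O | starting material
6 | lithium enolate of ethyl acetate (not isolated) | [Li]OC(=C)OCC | intermediate
7 | ethyl 6-[(tert-butyldiphenylsilyl)oxy]-3-oxohex-4-ynoate | CCOC(=O)CC(=O)C#CCO[Si](c1ccccc1)(c1ccccc1)C(C)(C)C | intermediate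
8 | ethyl (3R)-6-[(tert-butyldiphenylsilyl)oxy]-3-hydroxyhex-4-ynoate | CCOC(=O)C[C@@H](O)C#CCO[Si](c1ccccc1)(c1ccccc1)C(C)(C)C | intermediate
9 | allyl bromide | C=CCBr | starting material
10 | dilithium alkoxide–enolate of 8 (not isolated) | CCOC(O[Li])=C[C@@H](O[Li])C#CCO[Si](c1ccccc1)(c1ccccc1)C(C)(C)C | intermediate
11 | ethyl (2S,3R)-6-[(tert-butyldiphenylsilyl)oxy]-3-hydroxy-2-(prop-2-en-1-yl)hex-4-ynoate | CCOC(=O)[C@@H](CC=C)[C@@H](O)C#CCO[Si](c1ccccc1)(c1ccccc1)C(C)(C)C | intermediate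
12 | sodium alkenylalanate: five-membered O6–Al–C4=C5–C6 ring, Al carrying two 2-methoxyethoxy groups, ester already reduced (C8 oxygen drawn protonated; not isolated) | [Na+].C=CC[C@H](CO)[C@H]1O[Al-](OCCOC)(OCCOC)C(CO[Si](c2ccccc2)(c2ccccc2)C(C)(C)C)=C1 | intermediate
13 | (2R,3R,4Z)-6-[(tert-butyldiphenylsilyl)oxy]-5-iodo-2-(prop-2-en-1-yl)hex-4-ene-1,3-diol | OC[C@@H](CC=C)[C@@H](O)/C=C(\I)CO[Si](c1ccccc1)(c1ccccc1)C(C)(C)C | intermediate
14 | (2R,4R,5R)-4-[(1Z)-3-[(tert-butyldiphenylsilyl)oxy]-2-iodoprop-1-en-1-yl]-2-(4-methoxyphenyl)-5-(prop-2-en-1-yl)-1,3-dioxane | C=CC[C@@H]1CO[C@@H](c2ccc(OC)cc2)O[C@H]1/C=C(\I)CO[Si](c3ccccc3)(c3ccccc3)C(C)(C)C | intermediate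
15 | (2R,3R,4Z)-6-[(tert-butyldiphenylsilyl)oxy]-5-iodo-3-[(4-methoxybenzyl)oxy]-2-(prop-2-en-1-yl)hex-4-en-1-ol | OC[C@@H](CC=C)[C@@H](OCc1ccc(OC)cc1)/C=C(\I)CO[Si](c2ccccc2)(c2ccccc2)C(C)(C)C | intermediate
16 | (2S,3R,4Z)-6-[(tert-butyldiphenylsilyl)oxy]-5-iodo-3-[(4-methoxybenzyl)oxy]-2-(prop-2-en-1-yl)hex-4-enal | O=C[C@@H](CC=C)[C@@H](OCc1ccc(OC)cc1)/C=C(\I)CO[Si](c2ccccc2)(c2ccccc2)C(C)(C)C | intermediate
17 | Chan's diene, 1-methoxy-1,3-bis(trimethylsilyloxy)buta-1,3-diene | COC(O[Si](C)(C)C)=CC(=C)O[Si](C)(C)C | starting material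
18 | methyl (5S,6R,7R,8Z)-10-[(tert-butyldiphenylsilyl)oxy]-5-hydroxy-9-iodo-7-[(4-methoxybenzyl)oxy]-3-oxo-6-(prop-2-en-1-yl)dec-8-enoate | COC(=O)CC(=O)C[C@H](O)[C@@H](CC=C)[C@@H](OCc1ccc(OC)cc1)/C=C(\I)CO[Si](c2ccccc2)(c2ccccc2)C(C)(C)C | intermediate
19 | (6S)-6-[(4R,5R,6Z)-8-[(tert-butyldiphenylsilyl)oxy]-7-iodo-5-[(4-methoxybenzyl)oxy]octa-1,6-dien-4-yl]oxane-2,4-dione | O=C1CC(=O)C[C@H](O1)[C@@H](CC=C)[C@@H](OCc2ccc(OC)cc2)/C=C(\I)CO[Si](c3ccccc3)(c3ccccc3)C(C)(C)C | intermediate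
20 | (2S)-2-[(4R,5R,6Z)-8-[(tert-butyldiphenylsilyl)oxy]-7-iodo-5-[(4-methoxybenzyl)oxy]octa-1,6-dien-4-yl]-6-oxo-3,6-dihydro-2H-pyran-4-yl trifluoromethanesulfonate | O=C1C=C(OS(=O)(=O)C(F)(F)F)C[C@H](O1)[C@@H](CC=C)[C@@H](OCc2ccc(OC)cc2)/C=C(\I)CO[Si](c3ccccc3)(c3ccccc3)C(C)(C)C | intermediate
21 | (6S)-6-[(4R,5R,6Z)-8-[(tert-butyldiphenylsilyl)oxy]-7-iodo-5-[(4-methoxybenzyl)oxy]octa-1,6-dien-4-yl]-4-methyl-5,6-dihydro-2H-pyran-2-one | O=C1C=C(C)C[C@H](O1)[C@@H](CC=C)[C@@H](OCc2ccc(OC)cc2)/C=C(\I)CO[Si](c3ccccc3)(c3ccccc3)C(C)(C)C | intermediate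
22 | (2Z,5S,6R,7R,8Z)-10-[(tert-butyldiphenylsilyl)oxy]-9-iodo-7-[(4-methoxybenzyl)oxy]-3-methyl-6-(prop-2-en-1-yl)deca-2,8-diene-1,5-diol | OC/C=C(C)\C[C@H](O)[C@@H](CC=C)[C@@H](OCc1ccc(OC)cc1)/C=C(\I)CO[Si](c2ccccc2)(c2ccccc2)C(C)(C)C | intermediate
23 | (2R,3S,5S,6R,7R,8Z)-10-[(tert-butyldiphenylsilyl)oxy]-2,3-epoxy-9-iodo-7-[(4-methoxybenzyl)oxy]-3-methyl-6-(prop-2-en-1-yl)dec-8-ene-1,5-diol | OC[C@H]1O[C@@]1(C)C[C@H](O)[C@@H](CC=C)[C@@H](OCc2ccc(OC)cc2)/C=C(\I)CO[Si](c3ccccc3)(c3ccccc3)C(C)(C)C | intermediate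
24 | (2R,3S,5S,6S,7R,8Z)-10-[(tert-butyldiphenylsilyl)oxy]-2,3-epoxy-9-iodo-7-[(4-methoxybenzyl)oxy]-3-methyl-6-(prop-2-en-1-yl)-1,5-bis(triethylsilyloxy)dec-8-ene | CC[Si](CC)(CC)OC[C@H]1O[C@@]1(C)C[C@H](O[Si](CC)(CC)CC)[C@@H](CC=C)[C@@H](OCc2ccc(OC)cc2)/C=C(\I)CO[Si](c3ccccc3)(c3ccccc3)C(C)(C)C | intermediate
25 | 24 with the allyl group dihydroxylated to CH2CH(OH)CH2OH (epimer mixture; not isolated) | CC[Si](CC)(CC)OC[C@H]1O[C@@]1(C)C[C@H](O[Si](CC)(CC)CC)[C@@H](CC(O)CO)[C@@H](OCc2ccc(OC)cc2)/C=C(\I)CO[Si](c3ccccc3)(c3ccccc3)C(C)(C)C | intermediate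
26 | C12 aldehyde: 24 with the allyl group cut to CH2CHO on C7 (1R,10S,6R,7S,8S; 4Z) | CC[Si](CC)(CC)OC[C@H]1O[C@@]1(C)C[C@H](O[Si](CC)(CC)CC)[C@@H](CC=O)[C@@H](OCc2ccc(OC)cc2)/C=C(\I)CO[Si](c3ccccc3)(c3ccccc3)C(C)(C)C | intermediate
27 | 26 without the PMB group, free C6–OH (not isolated) | CC[Si](CC)(CC)OC[C@H]1O[C@@]1(C)C[C@H](O[Si](CC)(CC)CC)[C@@H](CC=O)[C@@H](O)/C=C(\I)CO[Si](c3ccccc3)(c3ccccc3)C(C)(C)C | intermediate
28 | five-membered lactol of 27 (O6–C12 hemiacetal, cis at C6/C7; anomer mixture) | CC[Si](CC)(CC)OC[C@H]1O[C@@]1(C)C[C@H](O[Si](CC)(CC)CC)[C@H]2CC(O)O[C@H]2/C=C(\I)CO[Si](c3ccccc3)(c3ccccc3)C(C)(C)C | intermediate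
29 | iodo γ-lactone: cis-fused 6,12-lactone with the (Z)-CH=C(I)CH2OTBDPS arm on C6 and the C8(OTES)–C9H2–epoxide(C14)–C2H2OTES arm on C7 (1R,10S,6R,7S,8S) | CC[Si](CC)(CC)OC[C@H]1O[C@@]1(C)C[C@H](O[Si](CC)(CC)CC)[C@H]2CC(=O)O[C@H]2/C=C(\I)CO[Si](c3ccccc3)(c3ccccc3)C(C)(C)C | intermediate
30 | tributyl(vinyl)stannane | C=C[Sn](CCCC)(CCCC)CCCC | starting material
31 | diene lactone: 29 with vinyl in place of iodine at C4 (1R,10S,6S,7S,8S; 4E by CIP, C6 cis to C3) | CC[Si](CC)(CC)OC[C@H]1O[C@@]1(C)C[C@H](O[Si](CC)(CC)CC)[C@H]2CC(=O)O[C@H]2/C=C(\C=C)CO[Si](c3ccccc3)(c3ccccc3)C(C)(C)C | intermediate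
32 | 31 with free C2–OH (not isolated) | OC[C@H]1O[C@@]1(C)C[C@H](O[Si](CC)(CC)CC)[C@H]2CC(=O)O[C@H]2/C=C(\C=C)CO[Si](c3ccccc3)(c3ccccc3)C(C)(C)C | intermediate
33 | epoxy aldehyde: 31 with C2 as CHO (CIP 1S,10S; same spatial arrangement) | O=C[C@H]1O[C@@]1(C)C[C@H](O[Si](CC)(CC)CC)[C@H]2CC(=O)O[C@H]2/C=C(\C=C)CO[Si](c3ccccc3)(c3ccccc3)C(C)(C)C | intermediate
34 | vinyl epoxide seco-lactone: 33 with CHO converted to CH=CH2 (1R,10S,6S,7S,8S) | C=C[C@H]1O[C@@]1(C)C[C@H](O[Si](CC)(CC)CC)[C@H]2CC(=O)O[C@H]2/C=C(\C=C)CO[Si](c3ccccc3)(c3ccccc3)C(C)(C)C | intermediate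
35 | macrocycle: ten-membered ring with 1,10-epoxide, cis C2=C3, C4=C5, saturated cis-6,12-lactone, C8-OTES, C15-OTBDPS (1R,10S,6S,7S,8S) | C1C(=O)O[C@H]2/C=C(CO[Si](c4ccccc4)(c4ccccc4)C(C)(C)C)\C=C/[C@H]3O[C@@]3(C)C[C@H](O[Si](CC)(CC)CC)[C@@H]12 | intermediate
36 | lithium enolate of lactone 35 (not isolated) | C1=C(O[Li])O[C@H]2/C=C(CO[Si](c4ccccc4)(c4ccccc4)C(C)(C)C)\C=C/[C@H]3O[C@@]3(C)C[C@H](O[Si](CC)(CC)CC)[C@@H]12 | intermediate
37 | Mannich base: 35 with CH2NMe2 on C11 (C11 epimers) | CN(C)CC1C(=O)O[C@H]2/C=C(CO[Si](c4ccccc4)(c4ccccc4)C(C)(C)C)\C=C/[C@H]3O[C@@]3(C)C[C@H](O[Si](CC)(CC)CC)[C@@H]12 | intermediate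
38 | 37 with free C8–OH (1R,10S,6S,7R,8S) | CN(C)CC1C(=O)O[C@H]2/C=C(CO[Si](c4ccccc4)(c4ccccc4)C(C)(C)C)\C=C/[C@H]3O[C@@]3(C)C[C@H](O)[C@@H]12 | intermediate
39 | (E)-but-2-enal (crotonaldehyde) | C/C=C/C=O | starting material
40 | (2Z)-2-iodobut-2-enal | I/C(=C\C)C=O | intermediate
41 | (2Z)-2-iodobut-2-en-1-ol | I/C(=C\C)CO | intermediate
42 | tert-butyl{[(2Z)-2-iodobut-2-en-1-yl]oxy}dimethylsilane | I/C(=C\C)CO[Si](C)(C)C(C)(C)C | intermediate
43 | alkenyllithium from 42, geometry retained (not isolated) | [Li]/C(=C\C)CO[Si](C)(C)C(C)(C)C | intermediate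
44 | (2Z)-2-({[tert-butyl(dimethyl)silyl]oxy}methyl)but-2-enoic acid | OC(=O)/C(=C\C)CO[Si](C)(C)C(C)(C)C | intermediate
45 | mixed anhydride of 44 with 2,4,6-trichlorobenzoic acid (not isolated) | O=C(OC(=O)/C(=C\C)CO[Si](C)(C)C(C)(C)C)c1c(Cl)cc(Cl)cc1Cl | intermediate
46 | 38 acylated at O8 with the Z acid 44 (Mannich base; 1R,10S,6S,7R,8S) | CN(C)CC1C(=O)O[C@H]2/C=C(CO[Si](c4ccccc4)(c4ccccc4)C(C)(C)C)\C=C/[C@H]3O[C@@]3(C)C[C@H](OC(=O)/C(=C\C)CO[Si](C)(C)C(C)(C)C)[C@@H]12 | intermediate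
47 | N-methyl quaternary ammonium iodide of 46 (not isolated) | C[N+](C)(C)CC1C(=O)O[C@H]2/C=C(CO[Si](c4ccccc4)(c4ccccc4)C(C)(C)C)\C=C/[C@H]3O[C@@]3(C)C[C@H](OC(=O)/C(=C\C)CO[Si](C)(C)C(C)(C)C)[C@@H]12.[I-] | intermediate
48 | target with C15-OTBDPS and side-chain OTBS (α-methylene lactone in place) | C=C1C(=O)O[C@H]2/C=C(CO[Si](c4ccccc4)(c4ccccc4)C(C)(C)C)\C=C/[C@H]3O[C@@]3(C)C[C@H](OC(=O)/C(=C\C)CO[Si](C)(C)C(C)(C)C)[C@@H]12 | intermediate
49 | CNP0293319.3: (1R,10S,6S,7R,8S)-1,10-epoxy-15-hydroxy-8-[(2Z)-2-(hydroxymethyl)but-2-enoyloxy]germacra-2,4,11(13)-trien-12,6-olide | C=C1C(=O)O[C@H]2/C=C(CO)\C=C/[C@H]3O[C@@]3(C)C[C@H](OC(=O)/C(=C\C)CO)[C@@H]12 | target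

## Step count and risk

Total step count: 31 (27 on the main chain, 4 for the side-chain acid).
Longest linear sequence: 27 steps (steps 1–24 and 29–31).

Three steps most likely to fail:

Step 22 (ring-closing metathesis). Ring contraction through the trisubstituted C4=C5 olefin, E/Z scrambling or oligomerisation are all conceivable for an ene–diene closure to a ten-membered ring. The fallback closes the ring by a palladium-free intramolecular sp2–sp2 coupling at C3–C4 instead. It sets out from iodo lactone 29. Me3SnSnMe3 with Pd(PPh3)4 (toluene, 80 °C; the epoxide is not yet allylic) gives the trimethylstannyl alkene F1 with retention. The Swern protocol of step 20 then gives the epoxy aldehyde F2. Stork–Zhao olefination (Ph3PCH2I+ I−, NaN(SiMe3)2, THF/DMPU, −78 °C) gives the (Z)-iodovinyl epoxide F3. Copper thiophene-2-carboxylate (CuO2CC4H3S, 3 equiv, NMP, 2 mM, 0 °C → rt) then couples the alkenyl iodide with the alkenylstannane, with retention at both olefins, and delivers macrocycle 35, where the route resumes at step 23.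

Step 23 (enolate aminomethylation of the macrocycle). LiN(iPr)2 may open the strained dienyl epoxide or deprotonate elsewhere. The fallback installs the aminomethyl group before the vinyl epoxide and the ring exist and carries it as a masked methylene lactone. It sets out from diene lactone 31. LiN(iPr)2 (THF, −78 °C) followed by CH2=NMe2+ I− gives the Mannich base F4. The Swern protocol gives the epoxy aldehyde F5, and Wittig methylenation gives the vinyl epoxide F6. Ring-closing metathesis of F6 as its p-toluenesulfonate salt (1 equiv TsOH·H2O to mask the amine, second-generation Grubbs catalyst, toluene, 60 °C), followed by a NaHCO3 wash, gives Mannich base 37, rejoining the route at step 24.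

Step 14 (Sharpless epoxidation). Z-trisubstituted allylic alcohols are the slowest and least selective substrate class for the titanium–tartrate system, and the free C8 hydroxyl can sequester titanium. The fallback dispenses with the directing hydroxyl and uses an organocatalytic dioxirane epoxidation. It sets out from diol 22. Et3SiCl/imidazole gives the bis(triethylsilyl) ether F7. Shi epoxidation (D-fructose-derived ketone catalyst 30 mol%, KHSO5, K2CO3, MeCN/CH2(OMe)2/aq. buffer, 0 °C) attacks only the electron-rich trisubstituted olefin. The spiro transition state, by analogy with 1-phenylcyclohexene giving the (R,R)-oxide, predicts the (1R,10S)-epoxide, which is compound 24, and the route continues at step 16.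

## Further compounds

F1 | step 22 | trimethylstannyl alkene: 29 with SnMe3 in place of iodine at C4, geometry retained | CC[Si](CC)(CC)OC[C@H]1O[C@@]1(C)C[C@H](O[Si](CC)(CC)CC)[C@H]2CC(=O)O[C@H]2/C=C(\[Sn](C)(C)C)CO[Si](c3ccccc3)(c3ccccc3)C(C)(C)C
F2 | step 22 | epoxy aldehyde: F1 with C2 as CHO | O=C[C@H]1O[C@@]1(C)C[C@H](O[Si](CC)(CC)CC)[C@H]2CC(=O)O[C@H]2/C=C(\[Sn](C)(C)C)CO[Si](c3ccccc3)(c3ccccc3)C(C)(C)C
F3 | step 22 | (Z)-iodovinyl epoxide: F2 with CHO converted to (Z)-CH=CHI | I/C=C\[C@H]1O[C@@]1(C)C[C@H](O[Si](CC)(CC)CC)[C@H]2CC(=O)O[C@H]2/C=C(\[Sn](C)(C)C)CO[Si](c3ccccc3)(c3ccccc3)C(C)(C)C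
F4 | step 23 | Mannich base of 31 (CH2NMe2 on C11; C11 epimers) | CC[Si](CC)(CC)OC[C@H]1O[C@@]1(C)C[C@H](O[Si](CC)(CC)CC)[C@H]2C(CN(C)C)C(=O)O[C@H]2/C=C(\C=C)CO[Si](c3ccccc3)(c3ccccc3)C(C)(C)C
F5 | step 23 | epoxy aldehyde from F4 (C2 as CHO) | O=C[C@H]1O[C@@]1(C)C[C@H](O[Si](CC)(CC)CC)[C@H]2C(CN(C)C)C(=O)O[C@H]2/C=C(\C=C)CO[Si](c3ccccc3)(c3ccccc3)C(C)(C)C
F6 | step 23 | vinyl epoxide from F5 | C=C[C@H]1O[C@@]1(C)C[C@H](O[Si](CC)(CC)CC)[C@H]2C(CN(C)C)C(=O)O[C@H]2/C=C(\C=C)CO[Si](c3ccccc3)(c3ccccc3)C(C)(C)C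
F7 | step 14 | bis(triethylsilyl) ether of diol 22 | CC[Si](CC)(CC)OC/C=C(C)\C[C@H](O[Si](CC)(CC)CC)[C@@H](CC=C)[C@@H](OCc1ccc(OC)cc1)/C=C(\I)CO[Si](c2ccccc2)(c2ccccc2)C(C)(C)C
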